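Beta had 76.6% of its substrate left at 6.00 min under 26 mol% of free catalyst, and that reading was what I carried to the next flasks.

| flask | substrate | reagent | free catalyst | remark | time |
|---|---|---|---|---|---|
| beta | 20 mM | 1.2 equiv | 26 mol% | run made earlier |  |
| teal | 20 mM | 1.20 equiv | 15 mol% |  | 12 min |
| amber | 20 mM | 1.20 equiv | 18 mol% |  | 12 min |
| red | 20 mM | 1.20 equiv | 22 mol% |  | 12 min |

beta run (percent of the substrate charged)

| time / min | catalyst intermediate D / % | target / % | substrate / % | catalyst intermediate C / % |
|---|---|---|---|---|
| 0.500 | 0.9 | 0.2 | 100.7 | 0.3 |
| 0.833 | 0 | 3.3 | 100.0 | 0 |
| 1.50 | 0.9 | 4.7 | 94.2 | 1.1 |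
| 3.00 | 0.3 | 11.2 | 86.5 | 1.7 |
| 6.00 | 0 | 23.2 | 76.6 | 1.3 |

(scatter of a reading: 1 percentage point)

- which of these there is most of at the end, counted by the substrate in it, teal (substrate / target / catalyst intermediate C / catalyst intermediate D)
- which of these there is most of at the end, counted by the substrate in it, amber (substrate / target / catalyst intermediate C / catalyst intermediate D)
- which of these there is most of at the end, counted by the substrate in it, red (substrate / target / catalyst intermediate C / catalyst intermediate D)
- the largest of these amounts at the end, in percent of the substrate charged, teal
- the largest of these amounts at the end, in percent of the substrate charged, amber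
- the largest of these amounts at the end, in percent of the substrate charged, red

- no earlier run changes the charge of free catalyst; that part of a forecast is a guess

From that reading I took 0.171 min⁻¹ as the specific rate s, the logarithm of charged over remaining c(substrate), per minute and per unit of catalyst loading. My zero case was that s stays the same in teal, amber and red, which beta alone cannot test. On that case my sum put the substrate at 12 min at 73.5% in teal, 69.1% in amber and 63.7% in red. Each of these is more than the 36.3% that the sum had reacted in red, and in beta's last reading catalyst intermediate C stood at 1.3% and catalyst intermediate D at 0%. So I expected substrate to be the largest amount in teal, amber and red.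

The forecast also named substrate in teal, amber and red, at 75%, 70.5% and 65.5%, each higher than my figure. It cautioned: “The order in catalyst is untested”.

The flasks gave substrate as the largest amount, at 75.2% in teal, 71.3% in amber and 66.5% in red.

    reagent + free catalyst → catalyst intermediate A (k = 72.0 M⁻¹ min⁻¹)
    catalyst intermediate A ⇌ catalyst intermediate B (K = 1.50, k = 13.0 min⁻¹)
    substrate + catalyst intermediate B → catalyst intermediate C (k = 27.0 M⁻¹ min⁻¹)
    catalyst intermediate C → catalyst intermediate D (k = 5.20 min⁻¹)
    catalyst intermediate D → free catalyst + target (k = 90.0 min⁻¹)
    2 reagent → self-condensation product (k = 15.0 M⁻¹ min⁻¹)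

The same sum on red's result at 12 min gave 0.155 min⁻¹. Red read at 30 min is where s parts from the flask: beta's s gave 32.4% substrate, but that flask held 56.8%, more than the reckoning, and its own s was 0.0857 min⁻¹, less than at 12 min. The amount to watch is c(reagent). Red at 12 min had 3.0% of its reagent left, less than its 67% of substrate. By 30 min the reagent, charged at 1.20 equiv, was the limiting reagent, with 0.019% of it left.

The earlier runs and the new flask come from a simulation with constants of no real substance.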